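Compound numbers 1–33 follow the order of the steps below and are used unchanged in every section.

## Analysis of the target

Target 33 is a trans-2-aryl-3-(hydroxymethyl)-2,3-dihydrobenzofuran (guaiacyl ring A on C2, benzo ring B, dihydrofuran ring C made of O1, C2, C3, C3a and C7a). Its C5 is tied through one methylene to C-α of a γ-butyrolactone (ring D), whose C-β carries a secondary benzylic alcohol on a second guaiacyl ring (ring E). The five stereocentres fall into two groups separated by ring B: C2 (S) and C3 (R), trans on ring C; and C-α (R) and C-β (R), trans on ring D, with the carbinol carbon (R) anti to the C-α branch when the chain C-γ–C-β–carbinol–ring E is drawn zigzag. Nothing relays configuration from one group to the other, so each must be set in absolute terms. The sensitive groups are two free phenols, a p-hydroxybenzylic alcohol that ionises under acid and can pull the lactone onto itself under base, the benzylic ether C2–O1 (acid, hydrogenolysis) and the epimerisable C-α. The difficulty is therefore absolute control of ring C without a directing handle, control of three contiguous centres around ring D, and a protecting-group set that leaves without acid, strong base or hydrogen. The strategy rests on ring B: it carries O1 on C7a and, on the neighbouring C3a, C3 with its CH2OH, which is the oxygen/carbon pattern of an ortho-quinone methide. C2 is then a single benzylic carbon between C3 and O1, so a one-carbon ylide bearing ring A can bridge the methide carbon and oxygen.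

## Retrosynthetic reasoning

33 from 32. All four hydroxyls are masked as silyl ethers in 32, so the last step needs only buffered fluoride. Acid would ionise the p-oxygenated benzylic positions and hydrogen would open the C2–O1 bond; both are avoided.

32 from 21 and 30 (through enolate 31). The C-α–CH2 bond is cut because it divides the molecule into two halves of similar size that share no stereocentre. Alkylation anti to the large C-β substituent sets C-α, and trans is also the thermodynamic arrangement of the only epimerisable centre. Growing ring D on the dihydrobenzofuran instead (arylidene succinate, hydrogenation, auxiliary aldol, selective reduction) would place alkoxide chemistry and three selectivity problems on the most valuable intermediate, and was set aside for that reason.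

30 from 28, 27, and from 25 with 9. The C-β–carbinol bond is cut as an anti-aldol, which sets both stereocentres of ring D's side arm in one reaction on cheap material. The imide carbonyl is then reduced to the CH2–O of the lactone, which closes onto the ester that was carried as the aldol α-substituent. The carbinol has to be silylated before reduction, because its free hydroxyl could form the isomeric lactone.

21 from 20 and 19. The C5 carbon is carried as an ester and adjusted to the benzylic bromide only after ring C exists.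

19 from 7 and 15 (key disconnection). The C2–C3 and O1–C2 bonds are cut; both end on C2, the only ring C carbon that does not belong to the substitution pattern of ring B. Cutting there returns a phenol with an ortho benzylic leaving group, that is, methide 16 on demand, and a benzylic sulfonium salt. This gives ring C and both of its stereocentres in one step from two fragments of equal weight. The forward reaction must generate 16 and ylide 17 in the same flask, join them faster than 16 decays, and transfer the chirality of the sulfide to C2 and, through the relative topicity of the C–C bond formation, to C3.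

7 from 5, 4, 3, 2 and 1. The sulfone comes from the ortho-hydroxybenzylic alcohol by acid-promoted exchange with 6. The diol comes from a vinyl group, and the vinyl group from ortho-formylation of 1 and methylenation. The benzylic centre is left racemic because it becomes trigonal in 16.

15 from 11 and 14. The salt is made by S-alkylation; 11 comes from 8 through 9 and 10, and the C2-symmetric sulfide 14 from diol 12 through 13 with double inversion. Aldehyde 9 serves twice, as the source of ring A and as the aldol acceptor for ring E.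

## Alternatives that were turned down

Alternative 1: The C3–C3a and O1–C2 bonds are cut, so that rings A–C arise from two molecules of one cinnamoyl monomer, the chiral imide A1. In the forward step Ag2O oxidises A1 to phenoxyl radicals, β–5 coupling forms C3–C3a, and the phenol closes onto the resulting quinone methide to give the trans bis-imide A2. The auxiliary in A1 is of the handedness that delivers (2S,3S)-A2.
- For: one step builds ring C, both stereocentres and the full carbon set of rings A–C from a single cheap monomer. In steps to the dihydrobenzofuran it is clearly stronger than the chosen route.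
- Against: radical dimerisation spreads material over several coupling modes. The auxiliary sits three atoms from the new C3 centre on a freely rotating acryloyl unit, so facial control is indirect. A2 carries two acyl imides that must be told apart, and a three-carbon enoyl chain on C5 where the target needs one carbon, so two carbons have to be excised after the C3 acyl group has been reduced and the ring A phenol protected.
- Comparison: the chosen strategy is longer to ring C, but it delivers C5 as a one-carbon ester already distinct from the C3 silyloxymethyl group, wastes no carbons, and places the controlling element on the reacting carbon itself.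

Alternative 2: The lactone C–O bond of ring D is cut back to the cyclobutanone A3. In the forward step a chiral phosphoric acid with aqueous H2O2 inserts oxygen next to one of the two diastereotopic CH2 groups and gives lactone A4.
- For: chirality at C-β comes from a catalyst, with no auxiliary to attach and remove; on atom economy it is stronger than the aldol used here.
- Against: A3 must already hold the carbinol stereocentre on a four-membered ring, which costs several steps. The catalyst has to distinguish two CH2 groups that differ only through a branched substituent, against or with the bias of the existing centre. Acid and peroxide meet an electron-rich silyloxyarene and an ionisable benzylic ether. Above all, the step addresses ring D only and leaves the harder problem, ring C, untouched.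
- Comparison: A4 is identical in constitution and configuration with lactone 30, which the chosen route reaches in four steps with both centres set together, and the chosen key step spends its risk on ring C instead.

Alternative 3: The C2–C3 bond is cut, with O1–C2 already present as a benzyl aryl ether in the aryldiazoacetate A5. In the forward step a chiral dirhodium tetracarboxylate such as Rh2(R-PTTL)4 forms the carbene, which inserts into the ether-activated benzylic C–H through a five-membered transition state to give the cis ester A6.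
- For: this is the best-precedented enantioselective entry to 2-aryl-2,3-dihydrobenzofurans, and it is catalytic. On certainty of reactivity and of enantiocontrol it is stronger than the chosen key step.
- Against: it gives the cis ring, so C3 must be epimerised and the ester reduced and protected. C5 arrives as a bromide that still has to be turned into the benzylic electrophile by metalation, formylation and reduction. A5 itself needs an arylacetate, O-benzylation and diazo transfer. The sequence is linear throughout.
- Comparison: the chosen strategy accepts a less proven ring formation and in return gives the trans ring directly, with C3 at the alcohol oxidation level, the C5 carbon in place and two fragments of equal size joined late.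

Key step: step 12

Remarks on the chemistry:
- The benzylic carbon of 4, 5 and 7 is racemic by design.
- Sulfide 14 is not assumed to be a catalogue item and is made in two steps.
- The sense of induction in steps 12 and 16 is taken from the accepted transition-state models of the parent reactions and is a prediction.

## Route

Step 1
Reactants: 1 methyl vanillate (methyl 4-hydroxy-3-methoxybenzoate)
Product: 2 methyl 3-formyl-4-hydroxy-5-methoxybenzoate
Conditions: hexamethylenetetramine, CF3CO2H, 90 °C; then 2 M HCl, 25 °C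
Reagents that add atoms: hexamethylenetetramine, C1N2CN3CN1CN(C2)C3; water, O
Why: Duff formylation; the phenol directs aminomethylation to its only free ortho position, and internal hydride transfer followed by hydrolysis gives the aldehyde. The ester is inert to the acid.

Step 2
Reactants: 2 methyl 3-formyl-4-hydroxy-5-methoxybenzoate
Product: 3 methyl 4-hydroxy-3-methoxy-5-vinylbenzoate
Conditions: Ph3PCH3Br (2.5 equiv), KOtBu (2.4 equiv), THF, 0 → 25 °C
Reagents that add atoms: methyltriphenylphosphonium bromide, C[P+](c1ccccc1)(c1ccccc1)c1ccccc1.[Br-]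
Why: Wittig methylenation; one equivalent of base is spent on the phenol, the phenoxide aldehyde still reacts with the unstabilised ylide, and the benzoate is not attacked at this temperature.

Step 3
Reactants: 3 methyl 4-hydroxy-3-methoxy-5-vinylbenzoate
Product: 4 methyl 3-(1,2-dihydroxyethyl)-4-hydroxy-5-methoxybenzoate (racemic)
Conditions: K2OsO4·2H2O (1 mol %), N-methylmorpholine N-oxide, acetone/H2O, 25 °C
Reagents that add atoms: N-methylmorpholine N-oxide, C[N+]1([O-])CCOCC1; water, O
Why: Upjohn dihydroxylation of a terminal styrene. The new centre is left racemic because it is erased when the methide forms in step 12.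

Step 4
Reactants: 4 methyl 3-(1,2-dihydroxyethyl)-4-hydroxy-5-methoxybenzoate (racemic)
Product: 5 methyl 3-[2-(tert-butyldiphenylsilyloxy)-1-hydroxyethyl]-4-hydroxy-5-methoxybenzoate (racemic)
Conditions: t-BuPh2SiCl (1.05 equiv), imidazole, CH2Cl2/DMF, 0 °C
Reagents that add atoms: tert-butyldiphenylsilyl chloride, CC(C)(C)[Si](Cl)(c1ccccc1)c1ccccc1
Why: Imidazole-mediated silylation is fastest at the unhindered primary hydroxyl; the benzylic hydroxyl and the doubly flanked, hydrogen-bonded phenol are too crowded for this bulky group. The diphenyl-tert-butylsilyl ether is chosen over the dimethyl analogue because it must survive the acid of step 5.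

Step 5
Reactants: 5 methyl 3-[2-(tert-butyldiphenylsilyloxy)-1-hydroxyethyl]-4-hydroxy-5-methoxybenzoate (racemic); 6 sodium p-toluenesulfinate
Product: 7 methyl 3-[2-(tert-butyldiphenylsilyloxy)-1-(p-tolylsulfonyl)ethyl]-4-hydroxy-5-methoxybenzoate (racemic)
Conditions: 6 (3 equiv), HCO2H/THF/H2O, 40 °C
Reagents that add atoms: none
Why: Acid-promoted substitution of an ortho-hydroxybenzylic alcohol; the ortho hydroxyl assists loss of water and sulfinate adds through sulfur. O-attack is reversible, so the sulfone is the thermodynamic product.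

Step 6
Reactants: 8 vanillin
Product: 9 3-methoxy-4-(triisopropylsilyloxy)benzaldehyde
Conditions: i-Pr3SiCl, imidazole, DMF, 25 °C
Reagents that add atoms: triisopropylsilyl chloride, CC(C)[Si](Cl)(C(C)C)C(C)C
Why: Phenol silylation. The triisopropylsilyl aryl ether is chosen because it has to survive carbonate in step 12 and hydride and amide bases later, yet leave with fluoride.

Step 7
Reactants: 9 3-methoxy-4-(triisopropylsilyloxy)benzaldehyde
Product: 10 [3-methoxy-4-(triisopropylsilyloxy)phenyl]methanol
Conditions: NaBH4, MeOH/THF, 0 °C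
Reagents that add atoms: none
Why: Borohydride reduction of an aryl aldehyde; the aryl silyl ether tolerates the short, cold exposure.

Step 8
Reactants: 10 [3-methoxy-4-(triisopropylsilyloxy)phenyl]methanol
Product: 11 4-(bromomethyl)-2-methoxy-1-(triisopropylsilyloxy)benzene
Conditions: CBr4, PPh3, CH2Cl2, 0 °C
Reagents that add atoms: carbon tetrabromide, BrC(Br)(Br)Br
Why: Appel bromination under neutral conditions, which spares the silyl ether.

Step 9
Reactants: 12 (2R,5R)-hexane-2,5-diol
Product: 13 (2R,5R)-hexane-2,5-diyl dimethanesulfonate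
Conditions: MeSO2Cl, Et3N, CH2Cl2, 0 °C
Reagents that add atoms: methanesulfonyl chloride, CS(=O)(=O)Cl
Why: O-sulfonylation with retention at both carbinol carbons.

Step 10
Reactants: 13 (2R,5R)-hexane-2,5-diyl dimethanesulfonate
Product: 14 (2S,5S)-2,5-dimethylthiolane
Conditions: Na2S·9H2O, DMSO, 25 °C; distillation
Reagents that add atoms: sodium sulfide, [Na+].[Na+].[S-2]
Why: Double SN2 displacement by sulfide, first intermolecular and then 5-exo-tet; both centres invert, so the (R,R)-diol gives the (S,S)-thiolane.

Step 11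
Reactants: 11 4-(bromomethyl)-2-methoxy-1-(triisopropylsilyloxy)benzene; 14 (2S,5S)-2,5-dimethylthiolane
Product: 15 (2S,5S)-1-[3-methoxy-4-(triisopropylsilyloxy)benzyl]-2,5-dimethylthiolan-1-ium trifluoromethanesulfonate
Conditions: LiOTf (3 equiv), CH2Cl2/H2O, 25 °C
Reagents that add atoms: lithium trifluoromethanesulfonate, [Li+].[O-]S(=O)(=O)C(F)(F)F
Why: S-alkylation of the sulfide; its C2 symmetry makes the two lone pairs equivalent, so a single sulfonium salt results. Triflate replaces bromide so that the salt cannot revert by bromide attack at the electron-rich benzylic carbon.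

Step 12
Reactants: 7 methyl 3-[2-(tert-butyldiphenylsilyloxy)-1-(p-tolylsulfonyl)ethyl]-4-hydroxy-5-methoxybenzoate (racemic); 15 (2S,5S)-1-[3-methoxy-4-(triisopropylsilyloxy)benzyl]-2,5-dimethylthiolan-1-ium trifluoromethanesulfonate
Product: 19 methyl (2S,3R)-3-[(tert-butyldiphenylsilyloxy)methyl]-7-methoxy-2-[3-methoxy-4-(triisopropylsilyloxy)phenyl]-2,3-dihydro-1-benzofuran-5-carboxylate, via ortho-quinone methide 16 (not isolated), via sulfonium ylide 17 (not isolated), via betaine 18 (not isolated)
Conditions: 15 (1.5 equiv), Cs2CO3 (3 equiv), MeCN, −20 → 0 °C, slow addition of 7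
Reagents that add atoms: none
Why: Cs2CO3 deprotonates the phenol of 7, whose phenoxide expels p-toluenesulfinate to give methide 16, and the same base reversibly deprotonates 15 to the semi-stabilised ylide 17. The ylide carbon adds to the exocyclic methide carbon (C2–C3 bond), which restores the arene and gives betaine 18, and the phenoxide then displaces the thiolane at C2 with inversion (O1–C2 bond), a 5-exo-tet closure of ring C. The closest known reaction type is the [4+1] annulation of base-generated ortho-quinone methides from 2-(1-tosylalkyl)phenols with sulfonium ylides to trans-2,3-dihydrobenzofurans, including variants steered by chiral sulfides; a benzylic ylide on an enolisable alkyl methide lies at the edge of that scope. C2 is controlled by the C2-symmetric thiolane: only one ylide exists, its aryl group points away from the ring, and the α-methyl group cis to the ylide carbon blocks one face, so that after inversion C2 should be S (the sense known for epoxidations with this class of sulfide, transposed to this connectivity). C3 is set in the same C–C bond formation, where the approach that keeps ring A and the silyloxymethyl group apart leads to the trans ring and hence C3 (R). The step needs capture of 16 to outrun its 1,5-hydrogen shift to a vinylphenol and its self-addition; the ester para to the methide oxygen raises its electrophilicity, and slow addition of 7 to an excess of 15 keeps 16 dilute. It also needs C–C bond formation to win over benzyl transfer from 15 to the phenoxide, which the fast loss of sulfinate from the hindered phenoxide should secure.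

Step 13
Reactants: 19 methyl (2S,3R)-3-[(tert-butyldiphenylsilyloxy)methyl]-7-methoxy-2-[3-methoxy-4-(triisopropylsilyloxy)phenyl]-2,3-dihydro-1-benzofuran-5-carboxylate
Product: 20 [(2S,3R)-3-[(tert-butyldiphenylsilyloxy)methyl]-7-methoxy-2-[3-methoxy-4-(triisopropylsilyloxy)phenyl]-2,3-dihydro-1-benzofuran-5-yl]methanol
Conditions: i-Bu2AlH (2.5 equiv), CH2Cl2, −78 → 0 °C; aq. potassium sodium tartrate
Reagents that add atoms: none
Why: Hydride reduction of the aryl ester to the benzylic alcohol; silyl ethers and the benzylic ether of ring C are inert and no stereocentre is touched.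

Step 14
Reactants: 20 [(2S,3R)-3-[(tert-butyldiphenylsilyloxy)methyl]-7-methoxy-2-[3-methoxy-4-(triisopropylsilyloxy)phenyl]-2,3-dihydro-1-benzofuran-5-yl]methanol
Product: 21 tert-butyl{[(2S,3R)-5-(bromomethyl)-7-methoxy-2-[3-methoxy-4-(triisopropylsilyloxy)phenyl]-2,3-dihydro-1-benzofuran-3-yl]methoxy}diphenylsilane
Conditions: CBr4, PPh3, CH2Cl2, −20 °C; used at once
Reagents that add atoms: carbon tetrabromide, BrC(Br)(Br)Br
Why: Appel bromination under neutral conditions. The product is a para-alkoxybenzylic bromide and is not stored.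

Step 15
Reactants: 22 (R)-4-benzyl-1,3-oxazolidin-2-one; 23 methyl 4-chloro-4-oxobutanoate
Product: 25 methyl 4-[(R)-4-benzyl-2-oxo-1,3-oxazolidin-3-yl]-4-oxobutanoate, via lithium oxazolidinide 24 (not isolated)
Conditions: n-BuLi, THF, −78 °C; then 23
Reagents that add atoms: none
Why: N-acylation of the lithiated auxiliary by the acid chloride; the methyl ester does not react at −78 °C.

Step 16
Reactants: 25 methyl 4-[(R)-4-benzyl-2-oxo-1,3-oxazolidin-3-yl]-4-oxobutanoate; 9 3-methoxy-4-(triisopropylsilyloxy)benzaldehyde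
Product: 27 methyl (3S,4R)-3-{[(R)-4-benzyl-2-oxo-1,3-oxazolidin-3-yl]carbonyl}-4-hydroxy-4-[3-methoxy-4-(triisopropylsilyloxy)phenyl]butanoate, via trimethylsilyl ether 26 (not isolated)
Conditions: MgCl2 (0.2 equiv), Et3N, Me3SiCl, EtOAc, 23 °C; then pyridinium p-toluenesulfonate, MeOH, 0 °C
Reagents that add atoms: none
Why: MgCl2-catalysed direct anti-aldol reaction of an N-acyloxazolidinone with a non-enolisable aldehyde; soft enolisation occurs only at the imide α-CH2 and gives the chelated Z-enolate. The aldehyde adds anti to the benzyl group of the auxiliary through a boat-like transition state, which should give the anti adduct with C3 (S) and the carbinol (R); O-silylation of the aldolate turns the catalyst over and blocks retro-aldol and lactonisation. Brief buffered methanolysis then removes only the trimethylsilyl group.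

Step 17
Reactants: 27 methyl (3S,4R)-3-{[(R)-4-benzyl-2-oxo-1,3-oxazolidin-3-yl]carbonyl}-4-hydroxy-4-[3-methoxy-4-(triisopropylsilyloxy)phenyl]butanoate
Product: 28 methyl (3S,4R)-3-{[(R)-4-benzyl-2-oxo-1,3-oxazolidin-3-yl]carbonyl}-4-(tert-butyldimethylsilyloxy)-4-[3-methoxy-4-(triisopropylsilyloxy)phenyl]butanoate
Conditions: t-BuMe2SiOTf, 2,6-lutidine, CH2Cl2, −78 → 0 °C
Reagents that add atoms: tert-butyldimethylsilyl trifluoromethanesulfonate, CC(C)(C)[Si](C)(C)OS(=O)(=O)C(F)(F)F
Why: Silylation of the hindered secondary benzylic alcohol with the silyl triflate. It is done at once, so that the free hydroxyl cannot close onto the methyl ester to give the isomeric lactone.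

Step 18
Reactants: 28 methyl (3S,4R)-3-{[(R)-4-benzyl-2-oxo-1,3-oxazolidin-3-yl]carbonyl}-4-(tert-butyldimethylsilyloxy)-4-[3-methoxy-4-(triisopropylsilyloxy)phenyl]butanoate
Product: 30 (R)-4-{(R)-(tert-butyldimethylsilyloxy)[3-methoxy-4-(triisopropylsilyloxy)phenyl]methyl}oxolan-2-one, via hydroxy ester 29 (not isolated)
Conditions: LiBH4 (1.1 equiv), MeOH (1.1 equiv), THF, 0 °C; then pyridinium p-toluenesulfonate (cat.), CH2Cl2, 25 °C
Reagents that add atoms: none
Why: Reductive removal of the auxiliary; LiBH4 attacks the activated imide carbonyl faster than the methyl ester. The new primary hydroxyl closes onto the ester (5-exo-trig) to give the lactone, and neither stereocentre is touched.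

Step 19
Reactants: 30 (R)-4-{(R)-(tert-butyldimethylsilyloxy)[3-methoxy-4-(triisopropylsilyloxy)phenyl]methyl}oxolan-2-one; 21 tert-butyl{[(2S,3R)-5-(bromomethyl)-7-methoxy-2-[3-methoxy-4-(triisopropylsilyloxy)phenyl]-2,3-dihydro-1-benzofuran-3-yl]methoxy}diphenylsilane
Product: 32 (3R,4R)-3-{[(2S,3R)-3-[(tert-butyldiphenylsilyloxy)methyl]-7-methoxy-2-[3-methoxy-4-(triisopropylsilyloxy)phenyl]-2,3-dihydro-1-benzofuran-5-yl]methyl}-4-{(R)-(tert-butyldimethylsilyloxy)[3-methoxy-4-(triisopropylsilyloxy)phenyl]methyl}oxolan-2-one, via lithium enolate 31 (not isolated)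
Conditions: LiN(SiMe3)2 (1.05 equiv), THF, −78 °C; then 21, DMPU, −78 → −40 °C
Reagents that add atoms: none
Why: Alkylation of a γ-butyrolactone lithium enolate; the bulky silyloxybenzyl group on C-β shields one face, so the benzylic bromide enters anti to it and C-α should be R (trans). The trans arrangement is also the thermodynamic one.

Step 20
Reactants: 32 (3R,4R)-3-{[(2S,3R)-3-[(tert-butyldiphenylsilyloxy)methyl]-7-methoxy-2-[3-methoxy-4-(triisopropylsilyloxy)phenyl]-2,3-dihydro-1-benzofuran-5-yl]methyl}-4-{(R)-(tert-butyldimethylsilyloxy)[3-methoxy-4-(triisopropylsilyloxy)phenyl]methyl}oxolan-2-one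
Product: 33 (3R,4R)-4-[(R)-hydroxy(4-hydroxy-3-methoxyphenyl)methyl]-3-{[(2S,3R)-2-(4-hydroxy-3-methoxyphenyl)-3-(hydroxymethyl)-7-methoxy-2,3-dihydro-1-benzofuran-5-yl]methyl}oxolan-2-one
Conditions: Bu4NF/AcOH (1:1, excess), THF, 0 → 25 °C
Reagents that add atoms: none
Why: Fluoride cleaves the two aryl, the primary and the secondary benzylic silyl ethers. The acetic acid buffer keeps phenols and the carbinol protonated, so neither lactone migration nor quinone-methide formation is triggered, and no acid strong enough to ionise the benzylic positions is present.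

## Compound list

1 | methyl vanillate (methyl 4-hydroxy-3-methoxybenzoate) | COC(=O)c1ccc(O)c(OC)c1 | starting material
2 | methyl 3-formyl-4-hydroxy-5-methoxybenzoate | COC(=O)c1cc(OC)c(O)c(C=O)c1 | intermediate
3 | methyl 4-hydroxy-3-methoxy-5-vinylbenzoate | COC(=O)c1cc(OC)c(O)c(C=C)c1 | intermediate
4 | methyl 3-(1,2-dihydroxyethyl)-4-hydroxy-5-methoxybenzoate (racemic) | COC(=O)c1cc(OC)c(O)c(C(O)CO)c1 | intermediate
5 | methyl 3-[2-(tert-butyldiphenylsilyloxy)-1-hydroxyethyl]-4-hydroxy-5-methoxybenzoate (racemic) | COC(=O)c1cc(OC)c(O)c(C(O)CO[Si](c2ccccc2)(c2ccccc2)C(C)(C)C)c1 | intermediate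
6 | sodium p-toluenesulfinate | Cc1ccc(S(=O)[O-])cc1.[Na+] | starting material
7 | methyl 3-[2-(tert-butyldiphenylsilyloxy)-1-(p-tolylsulfonyl)ethyl]-4-hydroxy-5-methoxybenzoate (racemic) | COC(=O)c1cc(OC)c(O)c(C(CO[Si](c2ccccc2)(c2ccccc2)C(C)(C)C)S(=O)(=O)c2ccc(C)cc2)c1 | intermediate
8 | vanillin | COc1cc(C=O)ccc1O | starting material
9 | 3-methoxy-4-(triisopropylsilyloxy)benzaldehyde | COc1cc(C=O)ccc1O[Si](C(C)C)(C(C)C)C(C)C | intermediate
10 | [3-methoxy-4-(triisopropylsilyloxy)phenyl]methanol | COc1cc(CO)ccc1O[Si](C(C)C)(C(C)C)C(C)C | intermediate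
11 | 4-(bromomethyl)-2-methoxy-1-(triisopropylsilyloxy)benzene | COc1cc(CBr)ccc1O[Si](C(C)C)(C(C)C)C(C)C | intermediate
12 | (2R,5R)-hexane-2,5-diol | C[C@@H](O)CC[C@@H](C)O | starting material
13 | (2R,5R)-hexane-2,5-diyl dimethanesulfonate | C[C@@H](OS(C)(=O)=O)CC[C@@H](C)OS(C)(=O)=O | intermediate
14 | (2S,5S)-2,5-dimethylthiolane | C[C@H]1CC[C@H](C)S1 | intermediate
15 | (2S,5S)-1-[3-methoxy-4-(triisopropylsilyloxy)benzyl]-2,5-dimethylthiolan-1-ium trifluoromethanesulfonate | C[C@H]1CC[C@H](C)[S+]1Cc2ccc(O[Si](C(C)C)(C(C)C)C(C)C)c(OC)c2.[O-]S(=O)(=O)C(F)(F)F | intermediate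
16 | ortho-quinone methide, methyl 3-[2-(tert-butyldiphenylsilyloxy)ethylidene]-5-methoxy-4-oxocyclohexa-1,5-diene-1-carboxylate (alkene geometry not specified) | COC(=O)C1=CC(=CCO[Si](c2ccccc2)(c2ccccc2)C(C)(C)C)C(=O)C(OC)=C1 | intermediate
17 | sulfonium ylide, (2S,5S)-2,5-dimethylthiolan-1-ium-1-yl [3-methoxy-4-(triisopropylsilyloxy)phenyl]methanide | C[C@H]1CC[C@H](C)[S+]1[CH-]c2ccc(O[Si](C(C)C)(C(C)C)C(C)C)c(OC)c2 | intermediate
18 | betaine, 2-{(2R,3R)-1-(tert-butyldiphenylsilyloxy)-3-[(2S,5S)-2,5-dimethylthiolan-1-ium-1-yl]-3-[3-methoxy-4-(triisopropylsilyloxy)phenyl]propan-2-yl}-6-methoxy-4-(methoxycarbonyl)phenolate | COc1cc([C@@H]([C@@H](CO[Si](c4ccccc4)(c5ccccc5)C(C)(C)C)c2cc(C(=O)OC)cc(OC)c2[O-])[S+]3[C@@H](C)CC[C@@H]3C)ccc1O[Si](C(C)C)(C(C)C)C(C)C | intermediate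
19 | methyl (2S,3R)-3-[(tert-butyldiphenylsilyloxy)methyl]-7-methoxy-2-[3-methoxy-4-(triisopropylsilyloxy)phenyl]-2,3-dihydro-1-benzofuran-5-carboxylate | COc1cc([C@H]2Oc3c(OC)cc(C(=O)OC)cc3[C@@H]2CO[Si](c4ccccc4)(c5ccccc5)C(C)(C)C)ccc1O[Si](C(C)C)(C(C)C)C(C)C | intermediate
20 | [(2S,3R)-3-[(tert-butyldiphenylsilyloxy)methyl]-7-methoxy-2-[3-methoxy-4-(triisopropylsilyloxy)phenyl]-2,3-dihydro-1-benzofuran-5-yl]methanol | COc1cc([C@H]2Oc3c(OC)cc(CO)cc3[C@@H]2CO[Si](c4ccccc4)(c5ccccc5)C(C)(C)C)ccc1O[Si](C(C)C)(C(C)C)C(C)C | intermediate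
21 | tert-butyl{[(2S,3R)-5-(bromomethyl)-7-methoxy-2-[3-methoxy-4-(triisopropylsilyloxy)phenyl]-2,3-dihydro-1-benzofuran-3-yl]methoxy}diphenylsilane | COc1cc([C@H]2Oc3c(OC)cc(CBr)cc3[C@@H]2CO[Si](c4ccccc4)(c5ccccc5)C(C)(C)C)ccc1O[Si](C(C)C)(C(C)C)C(C)C | intermediate
22 | (R)-4-benzyl-1,3-oxazolidin-2-one | O=C1N[C@H](Cc2ccccc2)CO1 | starting material
23 | methyl 4-chloro-4-oxobutanoate | COC(=O)CCC(Cl)=O | starting material
24 | N-lithio-(R)-4-benzyl-1,3-oxazolidin-2-one | [Li]N1[C@H](Cc2ccccc2)COC1=O | intermediate
25 | methyl 4-[(R)-4-benzyl-2-oxo-1,3-oxazolidin-3-yl]-4-oxobutanoate | COC(=O)CCC(=O)N1[C@H](Cc2ccccc2)COC1=O | intermediate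
26 | methyl (3S,4R)-3-{[(R)-4-benzyl-2-oxo-1,3-oxazolidin-3-yl]carbonyl}-4-[3-methoxy-4-(triisopropylsilyloxy)phenyl]-4-(trimethylsilyloxy)butanoate | COC(=O)C[C@@H]([C@@H](O[Si](C)(C)C)c1ccc(O[Si](C(C)C)(C(C)C)C(C)C)c(OC)c1)C(=O)N1[C@H](Cc2ccccc2)COC1=O | intermediate
27 | methyl (3S,4R)-3-{[(R)-4-benzyl-2-oxo-1,3-oxazolidin-3-yl]carbonyl}-4-hydroxy-4-[3-methoxy-4-(triisopropylsilyloxy)phenyl]butanoate | COC(=O)C[C@@H]([C@@H](O)c1ccc(O[Si](C(C)C)(C(C)C)C(C)C)c(OC)c1)C(=O)N1[C@H](Cc2ccccc2)COC1=O | intermediate
28 | methyl (3S,4R)-3-{[(R)-4-benzyl-2-oxo-1,3-oxazolidin-3-yl]carbonyl}-4-(tert-butyldimethylsilyloxy)-4-[3-methoxy-4-(triisopropylsilyloxy)phenyl]butanoate | COC(=O)C[C@@H]([C@@H](O[Si](C)(C)C(C)(C)C)c1ccc(O[Si](C(C)C)(C(C)C)C(C)C)c(OC)c1)C(=O)N1[C@H](Cc2ccccc2)COC1=O | intermediate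
29 | methyl (3R,4R)-4-(tert-butyldimethylsilyloxy)-3-(hydroxymethyl)-4-[3-methoxy-4-(triisopropylsilyloxy)phenyl]butanoate | COC(=O)C[C@H](CO)[C@@H](O[Si](C)(C)C(C)(C)C)c1ccc(O[Si](C(C)C)(C(C)C)C(C)C)c(OC)c1 | intermediate
30 | (R)-4-{(R)-(tert-butyldimethylsilyloxy)[3-methoxy-4-(triisopropylsilyloxy)phenyl]methyl}oxolan-2-one | O=C1C[C@H](CO1)[C@@H](O[Si](C)(C)C(C)(C)C)c2ccc(O[Si](C(C)C)(C(C)C)C(C)C)c(OC)c2 | intermediate
31 | lithium enolate of 30 | [Li]OC1=C[C@@H]([C@@H](O[Si](C)(C)C(C)(C)C)c2ccc(O[Si](C(C)C)(C(C)C)C(C)C)c(OC)c2)CO1 | intermediate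
32 | (3R,4R)-3-{[(2S,3R)-3-[(tert-butyldiphenylsilyloxy)methyl]-7-methoxy-2-[3-methoxy-4-(triisopropylsilyloxy)phenyl]-2,3-dihydro-1-benzofuran-5-yl]methyl}-4-{(R)-(tert-butyldimethylsilyloxy)[3-methoxy-4-(triisopropylsilyloxy)phenyl]methyl}oxolan-2-one | COc1cc([C@H]2Oc3c(OC)cc(C[C@H]4C(=O)OC[C@@H]4[C@@H](O[Si](C)(C)C(C)(C)C)c5ccc(O[Si](C(C)C)(C(C)C)C(C)C)c(OC)c5)cc3[C@@H]2CO[Si](c6ccccc6)(c7ccccc7)C(C)(C)C)ccc1O[Si](C(C)C)(C(C)C)C(C)C | intermediate
33 | (3R,4R)-4-[(R)-hydroxy(4-hydroxy-3-methoxyphenyl)methyl]-3-{[(2S,3R)-2-(4-hydroxy-3-methoxyphenyl)-3-(hydroxymethyl)-7-methoxy-2,3-dihydro-1-benzofuran-5-yl]methyl}oxolan-2-one | COc1cc([C@H]2Oc3c(OC)cc(C[C@H]4C(=O)OC[C@@H]4[C@@H](O)c4ccc(O)c(OC)c4)cc3[C@@H]2CO)ccc1O | target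

## Step count and least certain steps

Total: 20 steps. Longest linear sequence: 10 steps from 1 (steps 1–5, 12, 13, 14, 19, 20).

**Step 12 (key step).** The most likely failure is loss of methide 16 by its 1,5-hydrogen shift or by self-addition before the slowly formed benzylic ylide 17 captures it. Benzyl transfer from 15 to phenoxide or sulfinate can add to this, and because the C–C bond formation is irreversible, a poor trans/cis ratio or a weak transfer of chirality from the sulfide cannot be corrected afterwards. The fallback sets out from 3 and returns at 19, and builds ring C stepwise by known chemistry.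
- The phenol of 3 is protected as methyl 3-methoxy-4-(methoxymethoxy)-5-vinylbenzoate F1 (MeOCH2Cl, i-Pr2NEt).
- Hydroboration–oxidation (9-borabicyclononane, then NaBO3·4H2O) gives the arylethanol F2, and oxidation (TEMPO, PhI(OAc)2, aqueous MeCN) gives the arylacetic acid F3.
- The acid is joined, through its pivaloyl mixed anhydride, to the lithiated enantiomer of 22 to give imide F4.
- A boron-mediated syn-aldol reaction (Bu2BOTf, i-Pr2NEt) with 9 gives F5 and sets the future C3 under auxiliary control.
- LiBH4 gives diol F6, and t-BuPh2SiCl with imidazole gives the primary silyl ether F7.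
- CF3CO2H in CH2Cl2 then removes the methoxymethyl group and closes ring C through the benzylic cation, which should give the trans ring of 19 whatever the carbinol configuration.

**Step 16.** The most likely failure is lactonisation of the freed aldol 27 onto its methyl ester during removal of the trimethylsilyl group, or erosion of the anti selectivity because the ester competes for magnesium. The fallback sets out from 22 and 9 and returns at 30; it replaces the ester arm by an allyl group, which can neither chelate nor lactonise.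
- Acylation of 22 with pent-4-enoyl chloride gives imide F8.
- The same MgCl2 aldol gives the trimethylsilyl ether F9 and, after methanolysis, the aldol F10; silylation gives F11.
- LiBH4 gives the alcohol F12.
- Lemieux–Johnson cleavage (K2OsO4·2H2O, NaIO4, 2,6-lutidine) gives the lactol F13, and oxidation (TEMPO, PhI(OAc)2) gives 30.

**Step 5.** The most likely failure is slow ionisation of the benzylic alcohol, which is retarded by the β-silyloxy group and the ester, followed by loss of the silyl ether when the acid is forced. The fallback sets out from 4 and returns at 7 with the order of events reversed. The sulfone is made first from the diol in aqueous formic acid with 6, where nothing acid-labile is present, to give the hydroxy sulfone F14. Its primary hydroxyl is then silylated under non-basic activation (t-BuPh2SiCl, AgNO3, pyridine), which does not release the methide.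

**Step 18.** The most likely failure is over-reduction, either of the methyl ester or of the lactone once it has formed. The fallback sets out from 28 and returns at 30, and separates cleavage from reduction. LiOH/H2O2 hydrolyses the imide to the acid F15. BH3·SMe2, which reduces a carboxylic acid but not an ester, then gives hydroxy ester 29, which lactonises to 30.

**Step 19.** The most likely failure is decomposition of the electron-rich benzylic bromide 21 by self-alkylation before the enolate consumes it, or a second alkylation. The fallback sets out from 20 and 30 and returns at 32; it forms the same bond by olefination.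
- MnO2 oxidises 20 to the aldehyde F16.
- Enolate 31 is C-phosphorylated with ClP(O)(OEt)2 to the phosphonate F17.
- A Horner–Wadsworth–Emmons reaction of F17 with F16 gives the (E)-arylidene lactone F18.
- Conjugate reduction (NaBH4, NiCl2·6H2O) gives 32 together with its C-α epimer F19, and 1,8-diazabicyclo[5.4.0]undec-7-ene equilibrates the mixture to the trans compound 32.

## Further compounds

F1 | step 12 | methyl 3-methoxy-4-(methoxymethoxy)-5-vinylbenzoate | COCOc1c(OC)cc(C(=O)OC)cc1C=C
F2 | step 12 | methyl 3-(2-hydroxyethyl)-5-methoxy-4-(methoxymethoxy)benzoate | COCOc1c(OC)cc(C(=O)OC)cc1CCO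
F3 | step 12 | [3-methoxy-5-(methoxycarbonyl)-2-(methoxymethoxy)phenyl]acetic acid | COCOc1c(OC)cc(C(=O)OC)cc1CC(=O)O
F4 | step 12 | methyl 3-{2-[(S)-4-benzyl-2-oxo-1,3-oxazolidin-3-yl]-2-oxoethyl}-5-methoxy-4-(methoxymethoxy)benzoate | COCOc1c(OC)cc(C(=O)OC)cc1CC(=O)N1[C@@H](Cc2ccccc2)COC1=O
F5 | step 12 | methyl 3-{(2S,3S)-1-[(S)-4-benzyl-2-oxo-1,3-oxazolidin-3-yl]-3-hydroxy-3-[3-methoxy-4-(triisopropylsilyloxy)phenyl]-1-oxopropan-2-yl}-5-methoxy-4-(methoxymethoxy)benzoate | COCOc1c(OC)cc(C(=O)OC)cc1[C@@H]([C@H](O)c1ccc(O[Si](C(C)C)(C(C)C)C(C)C)c(OC)c1)C(=O)N1[C@@H](Cc2ccccc2)COC1=O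
F6 | step 12 | methyl 3-{(1S,2R)-1,3-dihydroxy-1-[3-methoxy-4-(triisopropylsilyloxy)phenyl]propan-2-yl}-5-methoxy-4-(methoxymethoxy)benzoate | COCOc1c(OC)cc(C(=O)OC)cc1[C@H](CO)[C@H](O)c1ccc(O[Si](C(C)C)(C(C)C)C(C)C)c(OC)c1
F7 | step 12 | methyl 3-{(1S,2R)-3-(tert-butyldiphenylsilyloxy)-1-hydroxy-1-[3-methoxy-4-(triisopropylsilyloxy)phenyl]propan-2-yl}-5-methoxy-4-(methoxymethoxy)benzoate | COCOc1c(OC)cc(C(=O)OC)cc1[C@H](CO[Si](c2ccccc2)(c2ccccc2)C(C)(C)C)[C@H](O)c1ccc(O[Si](C(C)C)(C(C)C)C(C)C)c(OC)c1
F8 | step 16 | (R)-4-benzyl-3-(pent-4-enoyl)-1,3-oxazolidin-2-one | C=CCCC(=O)N1[C@H](Cc2ccccc2)COC1=O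
F9 | step 16 | (R)-4-benzyl-3-[(2S)-2-{(R)-[3-methoxy-4-(triisopropylsilyloxy)phenyl](trimethylsilyloxy)methyl}pent-4-enoyl]-1,3-oxazolidin-2-one | C=CC[C@@H]([C@@H](O[Si](C)(C)C)c1ccc(O[Si](C(C)C)(C(C)C)C(C)C)c(OC)c1)C(=O)N1[C@H](Cc2ccccc2)COC1=O
F10 | step 16 | (R)-4-benzyl-3-[(2S)-2-{(R)-hydroxy[3-methoxy-4-(triisopropylsilyloxy)phenyl]methyl}pent-4-enoyl]-1,3-oxazolidin-2-one | C=CC[C@@H]([C@@H](O)c1ccc(O[Si](C(C)C)(C(C)C)C(C)C)c(OC)c1)C(=O)N1[C@H](Cc2ccccc2)COC1=O
F11 | step 16 | (R)-4-benzyl-3-[(2S)-2-{(R)-(tert-butyldimethylsilyloxy)[3-methoxy-4-(triisopropylsilyloxy)phenyl]methyl}pent-4-enoyl]-1,3-oxazolidin-2-one | C=CC[C@@H]([C@@H](O[Si](C)(C)C(C)(C)C)c1ccc(O[Si](C(C)C)(C(C)C)C(C)C)c(OC)c1)C(=O)N1[C@H](Cc2ccccc2)COC1=O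
F12 | step 16 | (2R)-2-{(R)-(tert-butyldimethylsilyloxy)[3-methoxy-4-(triisopropylsilyloxy)phenyl]methyl}pent-4-en-1-ol | C=CC[C@H](CO)[C@@H](O[Si](C)(C)C(C)(C)C)c1ccc(O[Si](C(C)C)(C(C)C)C(C)C)c(OC)c1
F13 | step 16 | (4R)-4-{(R)-(tert-butyldimethylsilyloxy)[3-methoxy-4-(triisopropylsilyloxy)phenyl]methyl}oxolan-2-ol (anomers) | OC1C[C@H](CO1)[C@@H](O[Si](C)(C)C(C)(C)C)c2ccc(O[Si](C(C)C)(C(C)C)C(C)C)c(OC)c2
F14 | step 5 | methyl 4-hydroxy-3-[2-hydroxy-1-(p-tolylsulfonyl)ethyl]-5-methoxybenzoate (racemic) | COC(=O)c1cc(OC)c(O)c(C(CO)S(=O)(=O)c2ccc(C)cc2)c1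
F15 | step 18 | (2S)-2-{(R)-(tert-butyldimethylsilyloxy)[3-methoxy-4-(triisopropylsilyloxy)phenyl]methyl}-4-methoxy-4-oxobutanoic acid | COC(=O)C[C@@H]([C@@H](O[Si](C)(C)C(C)(C)C)c1ccc(O[Si](C(C)C)(C(C)C)C(C)C)c(OC)c1)C(=O)O
F16 | step 19 | (2S,3R)-3-[(tert-butyldiphenylsilyloxy)methyl]-7-methoxy-2-[3-methoxy-4-(triisopropylsilyloxy)phenyl]-2,3-dihydro-1-benzofuran-5-carbaldehyde | COc1cc([C@H]2Oc3c(OC)cc(C=O)cc3[C@@H]2CO[Si](c4ccccc4)(c5ccccc5)C(C)(C)C)ccc1O[Si](C(C)C)(C(C)C)C(C)C
F17 | step 19 | diethyl {(4R)-4-{(R)-(tert-butyldimethylsilyloxy)[3-methoxy-4-(triisopropylsilyloxy)phenyl]methyl}-2-oxooxolan-3-yl}phosphonate (C3 epimers) | CCOP(=O)(OCC)C1C(=O)OC[C@@H]1[C@@H](O[Si](C)(C)C(C)(C)C)c2ccc(O[Si](C(C)C)(C(C)C)C(C)C)c(OC)c2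
F18 | step 19 | (3E,4R)-3-{[(2S,3R)-3-[(tert-butyldiphenylsilyloxy)methyl]-7-methoxy-2-[3-methoxy-4-(triisopropylsilyloxy)phenyl]-2,3-dihydro-1-benzofuran-5-yl]methylidene}-4-{(R)-(tert-butyldimethylsilyloxy)[3-methoxy-4-(triisopropylsilyloxy)phenyl]methyl}oxolan-2-one | COc1cc([C@H]2Oc3c(OC)cc(/C=C4/C(=O)OC[C@@H]4[C@@H](O[Si](C)(C)C(C)(C)C)c5ccc(O[Si](C(C)C)(C(C)C)C(C)C)c(OC)c5)cc3[C@@H]2CO[Si](c6ccccc6)(c7ccccc7)C(C)(C)C)ccc1O[Si](C(C)C)(C(C)C)C(C)C
F19 | step 19 | (3S,4R) C-α epimer of 32 (cis lactone) | COc1cc([C@H]2Oc3c(OC)cc(C[C@@H]4C(=O)OC[C@@H]4[C@@H](O[Si](C)(C)C(C)(C)C)c5ccc(O[Si](C(C)C)(C(C)C)C(C)C)c(OC)c5)cc3[C@@H]2CO[Si](c6ccccc6)(c7ccccc7)C(C)(C)C)ccc1O[Si](C(C)C)(C(C)C)C(C)C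
A1 | alternative 1 | 4-benzyl-3-[(E)-3-(4-hydroxy-3-methoxyphenyl)prop-2-enoyl]-1,3-oxazolidin-2-one (one enantiomer; hand of the auxiliary not drawn here or in A2) | COc1cc(/C=C/C(=O)N2C(Cc3ccccc3)COC2=O)ccc1O
A2 | alternative 1 | trans-(2S,3S) dehydrodimer of A1 (bis-imide; 2-aryl-2,3-dihydrobenzofuran with the 3-acyl and 5-propenoyl imides) | COc1cc([C@H]2Oc3c(OC)cc(/C=C/C(=O)N4C(Cc5ccccc5)COC4=O)cc3[C@@H]2C(=O)N2C(Cc3ccccc3)COC2=O)ccc1O
A3 | alternative 2 | 3-{(R)-(tert-butyldimethylsilyloxy)[3-methoxy-4-(triisopropylsilyloxy)phenyl]methyl}cyclobutan-1-one | O=C1CC(C1)[C@@H](O[Si](C)(C)C(C)(C)C)c1ccc(O[Si](C(C)C)(C(C)C)C(C)C)c(OC)c1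
A4 | alternative 2 | (R)-4-{(R)-(tert-butyldimethylsilyloxy)[3-methoxy-4-(triisopropylsilyloxy)phenyl]methyl}oxolan-2-one | C1C(=O)OC[C@@H]1[C@@H](O[Si](C)(C)C(C)(C)C)c1ccc(O[Si](C(C)C)(C(C)C)C(C)C)c(OC)c1
A5 | alternative 3 | methyl 2-{5-bromo-3-methoxy-2-[3-methoxy-4-(triisopropylsilyloxy)benzyloxy]phenyl}-2-diazoacetate | COC(=O)C(=[N+]=[N-])c1cc(Br)cc(OC)c1OCc1ccc(O[Si](C(C)C)(C(C)C)C(C)C)c(OC)c1
A6 | alternative 3 | methyl cis-(2S,3R)-5-bromo-7-methoxy-2-[3-methoxy-4-(triisopropylsilyloxy)phenyl]-2,3-dihydro-1-benzofuran-3-carboxylate | COc1cc([C@H]2Oc3c(OC)cc(Br)cc3[C@H]2C(=O)OC)ccc1O[Si](C(C)C)(C(C)C)C(C)C
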